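**Retrosynthetic overview**
1. Numbering used throughout: C1 (CH bearing isopropenyl), C2, C3=C4 (C4 carries the lactone C=O, C18), C5, C6 (O–CH), C7, C8 (CH–CO2Me), C9 (C=O), C10, C11 (C=O), C12(Me)–C13 (epoxide), C14.
2. C3=C4: intramolecular Horner–Wadsworth–Emmons reaction of an α-phosphono lactone with a C3 aldehyde; this closes the 14-membered ring last.
3. C10–C11 and ring opening: (S)-carvone epoxide supplies C11–C14, C1, C2 and three stereocentres; C3 is added as CH2OH, the acetoacetate γ-carbanion adds to the ring ketone, and oxidation/retro-aldol cleaves C11–C2.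
4. C5–C6 (key bond): a zinc homoenolate (β-zincio ester) adds to chloroacetaldehyde under chiral titanium catalysis, joining two natural acceptor carbons, setting C6 and giving the γ-lactone; C7–C8 follows by acetoacetate alkylation.
5. Ring order: epoxide (step 1), γ-lactone (step 3), carvone six-ring opened (step 7), macrocycle (step 8).

Assumption: C8 (between ketone and ester) is configurationally labile; the (S) configuration drawn is taken as the thermodynamic one in the macrocycle and is reached by equilibration in step 8.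

**Step 1**
Reactants: 1 (S)-(+)-carvone
Product: 2 (1S,4S,6S)-1-methyl-4-(prop-1-en-2-yl)-7-oxabicyclo[4.1.0]heptan-2-one (trans-carvone epoxide)
Conditions: 30% H2O2, NaOH (cat.), MeOH, 0 °C
Reagents that add atoms: hydrogen peroxide, OO
Why: Weitz–Scheffer nucleophilic epoxidation of the enone; hydroperoxide adds to the ring face opposite the isopropenyl group, so the epoxide carbons (later C12, C13) are set trans to the pool stereocentre (later C1), as is known for carvone.

**Step 2**
Reactants: 2 (1S,4S,6S)-1-methyl-4-(prop-1-en-2-yl)-7-oxabicyclo[4.1.0]heptan-2-one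
Product: 3 (1S,4S,6S)-3-(hydroxymethyl)-1-methyl-4-(prop-1-en-2-yl)-7-oxabicyclo[4.1.0]heptan-2-one (C3 epimers, mainly 3,4-trans)
Conditions: LDA, THF, −78 °C; CH2O (g); AcOH
Reagents that add atoms: formaldehyde, C=O
Why: The ring CH2 next to the ketone is the only enolisable position, and its kinetic lithium enolate undergoes an aldol addition to monomeric formaldehyde (hydroxymethylation), adding C3; the new centre at C2 is erased in step 7.

**Step 3**
Reactants: 4 1-ethoxy-1-(trimethylsilyloxy)cyclopropane; 5 chloroacetaldehyde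
Product: 8 (5R)-5-(chloromethyl)dihydrofuran-2(3H)-one, via zinc homoenolate 6 (not isolated), via hydroxy ester 7 (not isolated)
Conditions: 4 (2.2 equiv), ZnCl2, Et2O, rt, then evaporate; Ti(OiPr)4 (1.2 equiv), (1S,2S)-1,2-bis(trifluoromethanesulfonamido)cyclohexane (8 mol%), toluene, −20 °C, then 5 (anhydrous); aq. HCl; TsOH (cat.), toluene, 60 °C
Reagents that add atoms: none
Why: Proposed new method: ZnCl2 opens the siloxycyclopropane to the zinc homoenolate (Nakamura–Kuwajima), which is unreactive toward the aldehyde alone because of internal ester chelation, so alkyl transfer runs through the chiral titanium bis(sulfonamide) complex, which delivers the ester β-carbon to the Re face of 5 and sets C6 (R in 8) while joining two natural acceptor carbons (ester β-carbon and aldehyde carbon); acid then closes the γ-lactone; the closest known reactions are the TMSCl- or titanium-promoted additions of this zinc homoenolate to aldehydes and the Ti/bis(triflamide)-catalysed enantioselective additions of functionalised dialkylzincs, where the (1R,2R)-ligand gives Si-face attack.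

**Step 4**
Reactants: 8 (5R)-5-(chloromethyl)dihydrofuran-2(3H)-one
Product: 10 diethyl [(5R)-5-(chloromethyl)-2-oxotetrahydrofuran-3-yl]phosphonate (C3 epimers), via phosphonite 9 (not isolated)
Conditions: LDA, THF, −78 °C; ClP(OEt)2, −78 to 0 °C; 30% H2O2, 0 °C
Reagents that add atoms: diethyl chlorophosphite, CCOP(Cl)OCC; hydrogen peroxide, OO
Why: Wiemer C-phosphinylation: the lactone lithium enolate attacks the P(III) chloride at carbon and the phosphonite is oxidised to the phosphonate, installing the olefination handle at C4 without touching C6 (the C4 centre is lost in step 8).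

**Step 5**
Reactants: 10 diethyl [(5R)-5-(chloromethyl)-2-oxotetrahydrofuran-3-yl]phosphonate; 11 methyl acetoacetate
Product: 12 methyl 2-{[(2S)-4-(diethoxyphosphoryl)-5-oxotetrahydrofuran-2-yl]methyl}-3-oxobutanoate (epimers at butanoate C2 and ring C4)
Conditions: 11 (2 equiv), NaH (2 equiv), NaI (0.2 equiv), DMF, 65 °C
Reagents that add atoms: none
Why: Acetoacetic ester alkylation (SN2 with in situ Finkelstein exchange) by the soft sodium enolate of 11, which is too weak a base to disturb the phosphonate; C6 is not a reacting centre (its descriptor changes to S by priority only) and the new C8 centre is epimerisable.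

**Step 6**
Reactants: 12 methyl 2-{[(2S)-4-(diethoxyphosphoryl)-5-oxotetrahydrofuran-2-yl]methyl}-3-oxobutanoate; 3 (1S,4S,6S)-3-(hydroxymethyl)-1-methyl-4-(prop-1-en-2-yl)-7-oxabicyclo[4.1.0]heptan-2-one
Product: 13 methyl 4-[(1S,4S,6S)-2-hydroxy-3-(hydroxymethyl)-1-methyl-4-(prop-1-en-2-yl)-7-oxabicyclo[4.1.0]heptan-2-yl]-2-{[(2S)-4-(diethoxyphosphoryl)-5-oxotetrahydrofuran-2-yl]methyl}-3-oxobutanoate (mixture at the carbinol carbon and the labile centres)
Conditions: 12, LDA (3.2 equiv), THF, −78 to −20 °C; 3, LiHMDS (1.0 equiv), THF, −78 °C; combine, −78 to −40 °C; AcOH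
Reagents that add atoms: none
Why: Weiler-type polyanion addition: the γ-carbanion (C10), the last-formed and most nucleophilic site of the trianion of 12, adds to the ring ketone to make C10–C11, while the pre-formed alkoxide of 3 cannot be eliminated and both acidic units of 12 are protected as enolates; the new carbinol centre is destroyed in step 7.

**Step 7**
Reactants: 13 (diol adduct named in step 6)
Product: 15 methyl 2-{[(2S)-4-(diethoxyphosphoryl)-5-oxotetrahydrofuran-2-yl]methyl}-5-{(2S,3S)-2-methyl-3-[(2S)-4-oxo-2-(prop-1-en-2-yl)butyl]oxiran-2-yl}-3,5-dioxopentanoate, via hydroxy aldehyde 14 (not isolated)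
Conditions: TEMPO (10 mol%), PhI(OAc)2, CH2Cl2, rt; then DBU, −40 to 0 °C; AcOH
Reagents that add atoms: none
Why: TEMPO/PhI(OAc)2 oxidises only the primary alcohol, and the β-hydroxy aldehyde then undergoes a base-induced retro-aldol cleavage of C11–C2 that opens the six-membered ring to the C3 aldehyde and the C9/C11 1,3-diketone; the alternative cleavage of C10–C11 is blocked because the β-keto ester is held as its enolate, and no stereocentre of the target is touched.

**Step 8**
Reactants: 15 (seco keto aldehyde named in step 7)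
Product: 16 CNP0108136.1, the target macrocycle, (1R,3E,6S,8S,12S,13S) in the overview numbering
Conditions: LiCl, iPr2NEt, MeCN, 2 mM (slow addition), rt
Reagents that add atoms: none
Why: Masamune–Roush Horner–Wadsworth–Emmons macrocyclisation at high dilution closes the 14-membered ring and gives the (E)-alkylidene lactone (chain anti to the lactone carbonyl, as usual for α-phosphono γ-lactones), and under these mildly enolising conditions C8 settles in its thermodynamic configuration.

**Compound list**
1 | (S)-(+)-carvone, (5S)-2-methyl-5-(prop-1-en-2-yl)cyclohex-2-en-1-one | C=C(C)[C@@H]1CC(=O)C(C)=CC1 | starting material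
2 | (1S,4S,6S)-1-methyl-4-(prop-1-en-2-yl)-7-oxabicyclo[4.1.0]heptan-2-one | C=C(C)[C@@H]1CC(=O)[C@@]2(C)O[C@H]2C1 | intermediate
3 | (1S,4S,6S)-3-(hydroxymethyl)-1-methyl-4-(prop-1-en-2-yl)-7-oxabicyclo[4.1.0]heptan-2-one (C3 epimers) | C=C(C)[C@@H]1C(CO)C(=O)[C@@]2(C)O[C@H]2C1 | intermediate
4 | 1-ethoxy-1-(trimethylsilyloxy)cyclopropane | CCOC1(O[Si](C)(C)C)CC1 | starting material
5 | chloroacetaldehyde | O=CCCl | starting material
6 | bis(3-ethoxy-3-oxopropyl)zinc (zinc homoenolate) | CCOC(=O)CC[Zn]CCC(=O)OCC | intermediate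
7 | ethyl (4R)-5-chloro-4-hydroxypentanoate | CCOC(=O)CC[C@@H](O)CCl | intermediate
8 | (5R)-5-(chloromethyl)dihydrofuran-2(3H)-one | ClC[C@H]1CCC(=O)O1 | intermediate
9 | diethyl [(5R)-5-(chloromethyl)-2-oxotetrahydrofuran-3-yl]phosphonite (C3 epimers) | ClC[C@H]1CC(P(OCC)OCC)C(=O)O1 | intermediate
10 | diethyl [(5R)-5-(chloromethyl)-2-oxotetrahydrofuran-3-yl]phosphonate (C3 epimers) | ClC[C@H]1CC(P(=O)(OCC)OCC)C(=O)O1 | intermediate
11 | methyl acetoacetate | CC(=O)CC(=O)OC | starting material
12 | methyl 2-{[(2S)-4-(diethoxyphosphoryl)-5-oxotetrahydrofuran-2-yl]methyl}-3-oxobutanoate (epimers at butanoate C2 and ring C4) | CC(=O)C(C(=O)OC)C[C@H]1CC(P(=O)(OCC)OCC)C(=O)O1 | intermediate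
13 | methyl 4-[(1S,4S,6S)-2-hydroxy-3-(hydroxymethyl)-1-methyl-4-(prop-1-en-2-yl)-7-oxabicyclo[4.1.0]heptan-2-yl]-2-{[(2S)-4-(diethoxyphosphoryl)-5-oxotetrahydrofuran-2-yl]methyl}-3-oxobutanoate | C=C(C)[C@@H]1C(CO)C(O)(CC(=O)C(C(=O)OC)C[C@H]2CC(P(=O)(OCC)OCC)C(=O)O2)[C@@]3(C)O[C@H]3C1 | intermediate
14 | methyl 4-[(1S,4S,6S)-3-formyl-2-hydroxy-1-methyl-4-(prop-1-en-2-yl)-7-oxabicyclo[4.1.0]heptan-2-yl]-2-{[(2S)-4-(diethoxyphosphoryl)-5-oxotetrahydrofuran-2-yl]methyl}-3-oxobutanoate | C=C(C)[C@@H]1C(C=O)C(O)(CC(=O)C(C(=O)OC)C[C@H]2CC(P(=O)(OCC)OCC)C(=O)O2)[C@@]3(C)O[C@H]3C1 | intermediate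
15 | methyl 2-{[(2S)-4-(diethoxyphosphoryl)-5-oxotetrahydrofuran-2-yl]methyl}-5-{(2S,3S)-2-methyl-3-[(2S)-4-oxo-2-(prop-1-en-2-yl)butyl]oxiran-2-yl}-3,5-dioxopentanoate | C=C(C)[C@H](CC=O)C[C@@H]1O[C@]1(C)C(=O)CC(=O)C(C(=O)OC)C[C@H]2CC(P(=O)(OCC)OCC)C(=O)O2 | intermediate
16 | CNP0108136.1, (1R,3E,6S,8S,12S,13S) in the overview numbering | C=C(C)[C@@H]1C/C=C2\C[C@H](C[C@H](C(=O)OC)C(=O)CC(=O)[C@@]3(C)O[C@H]3C1)OC2=O | target

**Totals**
Total step count: 8. Longest linear sequence: 6 steps (steps 3, 4, 5, 6, 7, 8).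

**Steps most likely to fail, with fallbacks**

Step 3 (enantioselective homoenolate addition; the asymmetric variant is untested and the zinc reagent is sluggish). The fallback sets out from 5 and returns at 8. Brown allylation of 5 with the B-allyldiisopinocampheylborane antipode that attacks the Re face gives (2R)-1-chloropent-4-en-2-ol F1. Hydroboration with 9-BBN and NaBO3 oxidation gives (4R)-5-chloropentane-1,4-diol F2. TEMPO/PhI(OAc)2 oxidative lactonisation of the 1,4-diol then gives 8, so C5–C6 comes from a reagent-controlled allyl transfer instead of the homoenolate.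

Step 6 (addition of a bulky trianion to a hindered, enolisable ketone). The fallback sets out from 3 and returns at 13 by inverting the order of the two C–C bonds. The small dianion of 11 (NaH, then n-BuLi, with CeCl3) is added in excess to the lithium alkoxide of 3 to give methyl 4-[(1S,4S,6S)-2-hydroxy-3-(hydroxymethyl)-1-methyl-4-(prop-1-en-2-yl)-7-oxabicyclo[4.1.0]heptan-2-yl]-3-oxobutanoate F3. Compound 10 is converted with NaI in acetone to diethyl [(5R)-5-(iodomethyl)-2-oxotetrahydrofuran-3-yl]phosphonate F4. The β-keto ester of F3, whose C8 is the only doubly activated carbon at this stage, is alkylated with F4 (Cs2CO3, DMF, 0 °C to rt, kept short to avoid δ-lactonisation) to give 13.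

Step 8 (14-membered HWE in the presence of an acidic tricarbonyl unit; oligomers, pyrone formation or transannular Michael addition are possible). The fallback sets out from 3 and returns at 16 by moving the ring closure from C3=C4 to C7–C8. The adduct methyl 4-[(1S,4S,6S)-2-hydroxy-3-(hydroxymethyl)-1-methyl-4-(prop-1-en-2-yl)-7-oxabicyclo[4.1.0]heptan-2-yl]-3-oxobutanoate F3, made as above, is oxidised and opened (TEMPO/PhI(OAc)2, then DBU) to methyl 5-{(2S,3S)-2-methyl-3-[(2S)-4-oxo-2-(prop-1-en-2-yl)butyl]oxiran-2-yl}-3,5-dioxopentanoate F5. Intermolecular HWE of F5 with 10 (LiCl, iPr2NEt, MeCN) gives methyl 5-{(2S,3S)-3-[(2R,4E)-4-[(5R)-5-(chloromethyl)-2-oxodihydrofuran-3(2H)-ylidene]-2-(prop-1-en-2-yl)butyl]-2-methyloxiran-2-yl}-3,5-dioxopentanoate F6. The dianion of its 3,5-dioxo ester (NaH, then LDA; NaI, THF–DMPU, high dilution) alkylates at C8, its less stabilised carbon, and closes the ring to 16.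

**Further compounds**
F1 | step 3 | (2R)-1-chloropent-4-en-2-ol | C=CC[C@@H](O)CCl
F2 | step 3 | (4R)-5-chloropentane-1,4-diol | OCCC[C@@H](O)CCl
F3 | step 6 | methyl 4-[(1S,4S,6S)-2-hydroxy-3-(hydroxymethyl)-1-methyl-4-(prop-1-en-2-yl)-7-oxabicyclo[4.1.0]heptan-2-yl]-3-oxobutanoate | C=C(C)[C@@H]1C(CO)C(O)(CC(=O)CC(=O)OC)[C@@]2(C)O[C@H]2C1
F4 | step 6 | diethyl [(5R)-5-(iodomethyl)-2-oxotetrahydrofuran-3-yl]phosphonate | IC[C@H]1CC(P(=O)(OCC)OCC)C(=O)O1
F5 | step 8 | methyl 5-{(2S,3S)-2-methyl-3-[(2S)-4-oxo-2-(prop-1-en-2-yl)butyl]oxiran-2-yl}-3,5-dioxopentanoate | C=C(C)[C@H](CC=O)C[C@@H]1O[C@]1(C)C(=O)CC(=O)CC(=O)OC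
F6 | step 8 | methyl 5-{(2S,3S)-3-[(2R,4E)-4-[(5R)-5-(chloromethyl)-2-oxodihydrofuran-3(2H)-ylidene]-2-(prop-1-en-2-yl)butyl]-2-methyloxiran-2-yl}-3,5-dioxopentanoate | C=C(C)[C@H](C/C=C2\C[C@H](CCl)OC2=O)C[C@@H]1O[C@]1(C)C(=O)CC(=O)CC(=O)OC
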